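**Plan**
1. Retrosynthesis: first the N-Boc group on the unsubstituted indole is removed; then the quinone ring is cut on one side at two bonds at once, C(OMe)–C(=O) (the carbonyl next to the indol-3-yl-bearing carbon) and C(disubstituted indolyl)–C(=O) (the other carbonyl). This gives a two-carbon indol-3-yl ynol ether and a four-carbon maleoylcobalt metallacycle, which goes back to a squaric-acid-derived cyclobutenedione.
2. Enabling feature: the ring atoms C(=O)–C(indol-3-yl)=C(OMe)–C(=O) of the quinone are a ring-opened 3-aryl-4-methoxycyclobut-3-ene-1,2-dione, whose strained C(=O)–C(=O) bond adds to monovalent cobalt; the remaining C(indolyl)=C(OMe) pair is at the oxidation level of an alkyne.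
3. Alkyne half, forward: 7-bromoindole, C2 reverse prenylation (allylboration, then dehydrogenation), C7 prenylation (Suzuki–Miyaura), C3 iodination, Negishi coupling with methoxyethynylzinc chloride.
4. Four-carbon half, forward: squaric acid, its dichloride, substitution by indole C3 and methanolysis, N-Boc protection, cobalt insertion and ligand exchange.
5. The quinone ring is the only ring made (step 11); the N-Boc group is the only helper and leaves in the last step.
6. Stereochemistry: the target has no stereocentre, so only regiochemistry is controlled (para pattern of the quinone by polarity-matched insertion; 1,1-dimethylallyl against linear prenyl by the mechanisms of the two allyl transfers).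

Key step: step 11

Assumption: the target is achiral and has no stereogenic alkene; LiNEt2 and ClCo(PPh3)3 are taken as purchased reagents.

**Step 1**
Reactants: 1 4,4,5,5-tetramethyl-2-(3-methylbut-2-en-1-yl)-1,3,2-dioxaborolane (prenylboronic acid pinacol ester)
Product: 2 potassium trifluoro(3-methylbut-2-en-1-yl)borate
Conditions: KHF2 (aq., 4 equiv), MeOH, 25 °C; acetone extraction, Et2O precipitation
Reagents that add atoms: potassium hydrogen difluoride, F.[F-].[K+]
Why: Exchange of the pinacol ester for fluoride with KHF2 is the standard conversion of a boronic ester into its potassium trifluoroborate, and the allylic C–B bond is not touched.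

**Step 2**
Reactants: 3 7-bromo-1H-indole; 2 potassium trifluoro(3-methylbut-2-en-1-yl)borate
Product: 4 7-bromo-2-(2-methylbut-3-en-2-yl)-2,3-dihydro-1H-indole (racemic)
Conditions: BF3·OEt2 (2.5 equiv), CH2Cl2, 0 → 25 °C; aqueous work-up
Reagents that add atoms: none
Why: BF3 abstracts fluoride from 2 to give a Lewis-acidic prenyldifluoroborane that binds the nitrogen of the 3H-indole tautomer and transfers its allyl group to C2 through a six-membered chair transition state with allylic transposition (allylboration of a C=N bond), which should place the 1,1-dimethylallyl group at C2; the new C2 stereocentre forms as a racemate and is erased in step 3.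

**Step 3**
Reactants: 4 7-bromo-2-(2-methylbut-3-en-2-yl)-2,3-dihydro-1H-indole
Product: 5 7-bromo-2-(2-methylbut-3-en-2-yl)-1H-indole
Conditions: activated MnO2 (10 equiv), CH2Cl2, 25 °C
Reagents that add atoms: none
Why: Dehydrogenation of an indoline to the aromatic indole with MnO2 is a standard oxidation that should leave the aryl bromide and the unactivated vinyl group alone.

**Step 4**
Reactants: 5 7-bromo-2-(2-methylbut-3-en-2-yl)-1H-indole; 1 4,4,5,5-tetramethyl-2-(3-methylbut-2-en-1-yl)-1,3,2-dioxaborolane
Product: 6 2-(2-methylbut-3-en-2-yl)-7-(3-methylbut-2-en-1-yl)-1H-indole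
Conditions: PdCl2(IPent)(3-chloropyridine) (2 mol %; IPent = 1,3-bis[2,6-di(pentan-3-yl)phenyl]imidazol-2-ylidene), aq. KOH (5 M), THF, 70 °C
Reagents that add atoms: none
Why: In this Suzuki–Miyaura coupling of an allylboronate, the bulky carbene ligand lets the allylpalladium intermediate equilibrate and reductively eliminate at its unhindered CH2 terminus, which should give the linear prenyl group at C7 while the free N–H and the neopentyl-type vinyl group stay inert.

**Step 5**
Reactants: 6 2-(2-methylbut-3-en-2-yl)-7-(3-methylbut-2-en-1-yl)-1H-indole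
Product: 7 3-iodo-2-(2-methylbut-3-en-2-yl)-7-(3-methylbut-2-en-1-yl)-1H-indole
Conditions: NIS (1.0 equiv), DMF, −20 → 0 °C, dark; used directly
Reagents that add atoms: N-iodosuccinimide, O=C1CCC(=O)N1I
Why: Electrophilic aromatic iodination should occur at C3, the most nucleophilic position of a 2-alkylindole and far more reactive toward N-iodosuccinimide at low temperature than either alkene.

**Step 6**
Reactants: 7 3-iodo-2-(2-methylbut-3-en-2-yl)-7-(3-methylbut-2-en-1-yl)-1H-indole; 8 2-chloro-1,1-dimethoxyethane (chloroacetaldehyde dimethyl acetal)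
Product: 11 3-(methoxyethynyl)-2-(2-methylbut-3-en-2-yl)-7-(3-methylbut-2-en-1-yl)-1H-indole, via lithium methoxyacetylide 9 (not isolated), via methoxyethynylzinc chloride 10 (not isolated)
Conditions: 8 (2.5 equiv), LiNEt2 (7.5 equiv), THF, 0 °C; ZnCl2 (2.6 equiv), 0 °C; then 7, Pd(PtBu3)2 (5 mol %), THF, 25–40 °C; aq. NaHCO3 work-up, Et3N-deactivated silica
Reagents that add atoms: none
Why: Double elimination and deprotonation of the chloroacetal gives lithium methoxyacetylide, transmetalation to zinc tames its basicity, and Negishi coupling of the small linear alkynylzinc with the hindered 3-iodoindole under a bulky electron-rich phosphine–palladium catalyst should form the C3–C(sp) bond, the excess zinc reagent covering the shielded N–H and the basic work-up preserving the ynol ether.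

**Step 7**
Reactants: 12 squaric acid (3,4-dihydroxycyclobut-3-ene-1,2-dione)
Product: 13 squaric acid dichloride (3,4-dichlorocyclobut-3-ene-1,2-dione)
Conditions: (COCl)2 (2.2 equiv), DMF (cat.), toluene, 50 °C
Reagents that add atoms: oxalyl chloride, ClC(=O)C(=O)Cl
Why: Vilsmeier-type activation with oxalyl chloride and catalytic DMF converts the two vinylogous carboxylic acid OH groups into vinylogous acid chlorides.

**Step 8**
Reactants: 13 squaric acid dichloride; 14 1H-indole
Product: 16 3-(1H-indol-3-yl)-4-methoxycyclobut-3-ene-1,2-dione, via 3-chloro-4-(1H-indol-3-yl)cyclobutenedione 15 (not isolated)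
Conditions: Et2O, 0 → 25 °C; evaporate; MeOH, 65 °C
Reagents that add atoms: methanol, CO
Why: Uncatalysed Friedel–Crafts-type addition–elimination of indole C3 at one vinylogous acid chloride should stop at mono-substitution because the product is a deactivated vinylogous amide, and methanolysis of the remaining vinylogous acid chloride then gives the methyl enol ether.

**Step 9**
Reactants: 16 3-(1H-indol-3-yl)-4-methoxycyclobut-3-ene-1,2-dione
Product: 17 tert-butyl 3-(2-methoxy-3,4-dioxocyclobut-1-en-1-yl)-1H-indole-1-carboxylate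
Conditions: Boc2O (1.2 equiv), DMAP (5 mol %), MeCN, 25 °C
Reagents that add atoms: di-tert-butyl dicarbonate, CC(C)(C)OC(=O)OC(=O)OC(C)(C)C
Why: DMAP-catalysed N-acylation caps the acidic indole N–H, and the carbamate reduces the donation of this indole into the cyclobutenedione, which later keeps the two acyl carbons electronically distinct.

**Step 10**
Reactants: 17 tert-butyl 3-(2-methoxy-3,4-dioxocyclobut-1-en-1-yl)-1H-indole-1-carboxylate
Product: 19 chloro(dimethylglyoxime)(pyridine)cobalt maleoyl complex (cobaltacyclopent-3-ene-2,5-dione carrying the N-Boc-indol-3-yl and methoxy groups), via chlorobis(triphenylphosphine)cobalt maleoyl complex 18 (not isolated)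
Conditions: ClCo(PPh3)3 (1.1 equiv), PhH, 25 °C, Ar; then dimethylglyoxime (1.2 equiv), pyridine, 25 °C
Reagents that add atoms: chlorotris(triphenylphosphine)cobalt, Cl[Co-3]([P+](c1ccccc1)(c1ccccc1)c1ccccc1)([P+](c1ccccc1)(c1ccccc1)c1ccccc1)[P+](c1ccccc1)(c1ccccc1)c1ccccc1; dimethylglyoxime, CC(=NO)C(C)=NO; pyridine, c1ccncc1
Why: Strain-driven oxidative addition of monovalent cobalt into the C(=O)–C(=O) bond of the cyclobutenedione (C–C bond activation) gives the five-membered maleoyl metallacycle of trivalent cobalt, and ligand substitution of the two phosphines by dimethylglyoxime and pyridine should give the air-stable complex that is reactive toward alkynes.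

**Step 11**
Reactants: 19 chloro(dimethylglyoxime)(pyridine)cobalt maleoyl complex; 11 3-(methoxyethynyl)-2-(2-methylbut-3-en-2-yl)-7-(3-methylbut-2-en-1-yl)-1H-indole
Product: 20 tert-butyl 3-{2,5-dimethoxy-4-[2-(2-methylbut-3-en-2-yl)-7-(3-methylbut-2-en-1-yl)-1H-indol-3-yl]-3,6-dioxocyclohexa-1,4-dien-1-yl}-1H-indole-1-carboxylate
Conditions: 11 (1.2 equiv), Zn(OTf)2 (1.2 equiv), 2,6-di-tert-butylpyridine (0.5 equiv), 4 Å molecular sieves, ClCH2CH2Cl, 25 → 50 °C, Ar; then air, silica plug
Reagents that add atoms: none
Why: Zn(OTf)2 takes pyridine (or chloride) off the trivalent cobalt of 19, the ynol ether 11 binds at the freed site cis to both acyl carbons, one Co–acyl bond migrates onto the alkyne to give a seven-membered cobaltacycle, and C–C reductive elimination closes the quinone and releases monovalent cobalt, so both ring bonds are made in one operation. The closest known reaction type is the Lewis-acid-promoted quinone annulation of maleoylcobalt and phthaloylcobalt dimethylglyoxime complexes with alkynes. The six-membered ring closes as a metal-templated [4+2] union (alkyne insertion, then reductive elimination from the seven-membered metallacycle), driven by the strain energy of the cyclobutenedione that the C–C oxidative addition stored in 19 and by formation of the quinone. No stereocentre is formed. The selectivity needed is regiochemical (2,5- against 2,6-dimethoxy) and should follow from matched polarity and size: cobalt binds the nucleophilic, bulky, indolyl-bearing alkyne carbon, the migrating acyl goes to the small, electrophilic O-bearing carbon, and the acyl that migrates should be the more electron-rich vinylogous-ester acyl next to the indolyl carbon of 19, because the N-Boc group switches off the competing vinylogous-amide donation of that indole into the other acyl group. Chemoselectivity rests on the alkyne being a far better ligand than the prenyl and vinyl alkenes, on the blocked C3 and shielded N–H of the indole in 11, and on the hindered pyridine base that removes adventitious acid before it can hydrate the ynol ether.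

**Step 12**
Reactants: 20 tert-butyl 3-{2,5-dimethoxy-4-[2-(2-methylbut-3-en-2-yl)-7-(3-methylbut-2-en-1-yl)-1H-indol-3-yl]-3,6-dioxocyclohexa-1,4-dien-1-yl}-1H-indole-1-carboxylate
Product: 21 2,5-dimethoxy-3-(1H-indol-3-yl)-6-[2-(2-methylbut-3-en-2-yl)-7-(3-methylbut-2-en-1-yl)-1H-indol-3-yl]cyclohexa-2,5-diene-1,4-dione (target)
Conditions: NaOMe (0.3 equiv), dry MeOH/THF, 0 → 25 °C; AcOH quench
Reagents that add atoms: none
Why: The indole carbamate, activated by the quinonyl group at C3, should be cleaved by catalytic methoxide (transacylation to a mixed carbonate), while addition–elimination of methoxide at the methoxyquinone carbons is degenerate, so the vinylogous esters survive under anhydrous conditions.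

**Compound list**
1 | 4,4,5,5-tetramethyl-2-(3-methylbut-2-en-1-yl)-1,3,2-dioxaborolane | CC(C)=CCB1OC(C)(C)C(C)(C)O1 | starting material
2 | potassium trifluoro(3-methylbut-2-en-1-yl)borate | CC(C)=CC[B-](F)(F)F.[K+] | intermediate
3 | 7-bromo-1H-indole | Brc1cccc2cc[nH]c12 | starting material
4 | 7-bromo-2-(2-methylbut-3-en-2-yl)-2,3-dihydro-1H-indole (racemic) | C=CC(C)(C)C1Cc2cccc(Br)c2N1 | intermediate
5 | 7-bromo-2-(2-methylbut-3-en-2-yl)-1H-indole | C=CC(C)(C)c1cc2cccc(Br)c2[nH]1 | intermediate
6 | 2-(2-methylbut-3-en-2-yl)-7-(3-methylbut-2-en-1-yl)-1H-indole | C=CC(C)(C)c1cc2cccc(CC=C(C)C)c2[nH]1 | intermediate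
7 | 3-iodo-2-(2-methylbut-3-en-2-yl)-7-(3-methylbut-2-en-1-yl)-1H-indole | C=CC(C)(C)c1[nH]c2c(CC=C(C)C)cccc2c1I | intermediate
8 | 2-chloro-1,1-dimethoxyethane | COC(CCl)OC | starting material
9 | lithium methoxyacetylide (formed in the flask) | [Li]C#COC | intermediate
10 | methoxyethynylzinc chloride (formed in the flask) | COC#C[Zn]Cl | intermediate
11 | 3-(methoxyethynyl)-2-(2-methylbut-3-en-2-yl)-7-(3-methylbut-2-en-1-yl)-1H-indole | C=CC(C)(C)c1[nH]c2c(CC=C(C)C)cccc2c1C#COC | intermediate
12 | squaric acid | OC1=C(O)C(=O)C1=O | starting material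
13 | squaric acid dichloride | ClC1=C(Cl)C(=O)C1=O | intermediate
14 | 1H-indole | c1ccc2[nH]ccc2c1 | starting material
15 | 3-chloro-4-(1H-indol-3-yl)cyclobut-3-ene-1,2-dione (formed in the flask) | ClC1=C(c2c[nH]c3ccccc23)C(=O)C1=O | intermediate
16 | 3-(1H-indol-3-yl)-4-methoxycyclobut-3-ene-1,2-dione | COC1=C(c2c[nH]c3ccccc23)C(=O)C1=O | intermediate
17 | tert-butyl 3-(2-methoxy-3,4-dioxocyclobut-1-en-1-yl)-1H-indole-1-carboxylate | COC1=C(c2cn(C(=O)OC(C)(C)C)c3ccccc23)C(=O)C1=O | intermediate
18 | chlorobis(triphenylphosphine)cobalt maleoyl complex (formed in the flask) | O=C1C(c2cn(C(=O)OC(C)(C)C)c3ccccc23)=C(OC)C(=O)[Co-2]1(Cl)([P+](c1ccccc1)(c1ccccc1)c1ccccc1)[P+](c1ccccc1)(c1ccccc1)c1ccccc1 | intermediate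
19 | chloro(dimethylglyoxime)(pyridine)cobalt maleoyl complex | CC1=[N+](O)[Co-3]2(Cl)([n+]3ccccc3)([N+](O)=C1C)C(=O)C(c1cn(C(=O)OC(C)(C)C)c3ccccc13)=C(OC)C2=O | intermediate
20 | tert-butyl 3-{2,5-dimethoxy-4-[2-(2-methylbut-3-en-2-yl)-7-(3-methylbut-2-en-1-yl)-1H-indol-3-yl]-3,6-dioxocyclohexa-1,4-dien-1-yl}-1H-indole-1-carboxylate | C=CC(C)(C)c1[nH]c2c(CC=C(C)C)cccc2c1C1=C(OC)C(=O)C(c2cn(C(=O)OC(C)(C)C)c3ccccc23)=C(OC)C1=O | intermediate
21 | 2,5-dimethoxy-3-(1H-indol-3-yl)-6-[2-(2-methylbut-3-en-2-yl)-7-(3-methylbut-2-en-1-yl)-1H-indol-3-yl]cyclohexa-2,5-diene-1,4-dione | C=CC(C)(C)c1[nH]c2c(CC=C(C)C)cccc2c1C1=C(OC)C(=O)C(c2c[nH]c3ccccc23)=C(OC)C1=O | target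

**Totals**
Total step count: 12. Longest linear sequence: 8 steps (steps 1, 2, 3, 4, 5, 6, 11, 12).

**Steps most likely to fail**

Step 11. The insertion may pair the O-bearing alkyne carbon with the acyl carbon next to C–OMe (for instance if the Lewis acid binds the vinylogous-ester carbonyl instead of pyridine), which would lead to the 2,6-dimethoxy pattern. The insertion may also be slow at the hindered indolyl terminus, and the ynol ether may be hydrated before it inserts. The fallback sets out from 14 and 6 and comes back at 21, and fixes the para pattern through the reagent. Indole 14 is added under HCl in THF to 2,5-dichloro-1,4-benzoquinone to give 2,5-dichloro-3-(1H-indol-3-yl)benzene-1,4-diol F1, which DDQ oxidises to 2,5-dichloro-3-(1H-indol-3-yl)cyclohexa-2,5-diene-1,4-dione F2. Conjugate addition of 6 in AcOH at the only remaining C–H position gives 2,5-dichloro-3-(1H-indol-3-yl)-6-[2-(2-methylbut-3-en-2-yl)-7-(3-methylbut-2-en-1-yl)-1H-indol-3-yl]benzene-1,4-diol F3, and DDQ gives the corresponding 2,5-dichloro-3,6-bis(indolyl)cyclohexa-2,5-diene-1,4-dione F4. NaOMe in MeOH then replaces both vinylic chlorides by addition–elimination and gives 21.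

Step 6. Oxidative addition at the hindered, electron-rich, N-unprotected 3-iodoindole may be slow, protodeiodination may compete, and the ynol ether may be lost by hydration on isolation. The fallback sets out from 6 and comes back at 11 without palladium or the iodide. Friedel–Crafts acylation at C3 with methoxyacetyl chloride and Et2AlCl in CH2Cl2 gives 2-methoxy-1-[2-(2-methylbut-3-en-2-yl)-7-(3-methylbut-2-en-1-yl)-1H-indol-3-yl]ethan-1-one F5. KN(SiMe3)2 (2.2 equiv) and PhNTf2 convert it into (Z)-2-methoxy-1-[2-(2-methylbut-3-en-2-yl)-7-(3-methylbut-2-en-1-yl)-1H-indol-3-yl]ethenyl trifluoromethanesulfonate F6. Anti elimination of triflate with KOtBu in THF at −78 °C gives 11, which would be carried into step 11 without storage.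

Step 2. Allyl transfer may be sluggish or misdirected (no reaction, or attack at C3), because the C7 bromine hinders boron–nitrogen binding and the transfer has to build a quaternary carbon. The fallback sets out from 3 and comes back at 5, replacing steps 2 and 3. Sulfenylation at C3 with MeSSMe and catalytic I2 in DMSO gives 7-bromo-3-(methylsulfanyl)-1H-indole F7. S-Alkylation with prenyl bromide gives (7-bromo-1H-indol-3-yl)(methyl)(3-methylbut-2-en-1-yl)sulfonium bromide F8. With K2CO3 this undergoes the charge-accelerated thio-Claisen rearrangement, with allylic transposition, to 7-bromo-2-(2-methylbut-3-en-2-yl)-3-(methylsulfanyl)-1H-indole F9. Protodesulfenylation with TFA and 2-mercaptobenzoic acid, a metal-free method that spares the aryl bromide and the vinyl group, gives 5.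

**Further compounds**
F1 | step 11 | 2,5-dichloro-3-(1H-indol-3-yl)benzene-1,4-diol | Oc1c(Cl)c(-c2c[nH]c3ccccc23)c(O)c(Cl)c1
F2 | step 11 | 2,5-dichloro-3-(1H-indol-3-yl)cyclohexa-2,5-diene-1,4-dione | O=C1C=C(Cl)C(=O)C(c2c[nH]c3ccccc23)=C1Cl
F3 | step 11 | 2,5-dichloro-3-(1H-indol-3-yl)-6-[2-(2-methylbut-3-en-2-yl)-7-(3-methylbut-2-en-1-yl)-1H-indol-3-yl]benzene-1,4-diol | Oc1c(Cl)c(-c2c[nH]c3ccccc23)c(O)c(Cl)c1-c1c(C(C)(C)C=C)[nH]c2c(CC=C(C)C)cccc12
F4 | step 11 | 2,5-dichloro-3-(1H-indol-3-yl)-6-[2-(2-methylbut-3-en-2-yl)-7-(3-methylbut-2-en-1-yl)-1H-indol-3-yl]cyclohexa-2,5-diene-1,4-dione | C=CC(C)(C)c1[nH]c2c(CC=C(C)C)cccc2c1C1=C(Cl)C(=O)C(c2c[nH]c3ccccc23)=C(Cl)C1=O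
F5 | step 6 | 2-methoxy-1-[2-(2-methylbut-3-en-2-yl)-7-(3-methylbut-2-en-1-yl)-1H-indol-3-yl]ethan-1-one | C=CC(C)(C)c1[nH]c2c(CC=C(C)C)cccc2c1C(=O)COC
F6 | step 6 | (Z)-2-methoxy-1-[2-(2-methylbut-3-en-2-yl)-7-(3-methylbut-2-en-1-yl)-1H-indol-3-yl]ethenyl trifluoromethanesulfonate | CO/C=C(\OS(=O)(=O)C(F)(F)F)c1c(C(C)(C)C=C)[nH]c2c(CC=C(C)C)cccc12
F7 | step 2 | 7-bromo-3-(methylsulfanyl)-1H-indole | CSc1c[nH]c2c(Br)cccc12
F8 | step 2 | (7-bromo-1H-indol-3-yl)(methyl)(3-methylbut-2-en-1-yl)sulfonium bromide | C[S+](CC=C(C)C)c1c[nH]c2c(Br)cccc12.[Br-]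
F9 | step 2 | 7-bromo-2-(2-methylbut-3-en-2-yl)-3-(methylsulfanyl)-1H-indole | C=CC(C)(C)c1[nH]c2c(Br)cccc2c1SC
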